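Ring B of the target carries on neighbouring carbons C9 and C10 a lactone carbonyl (C20) and a propanoate arm (C1–C3) that are cis; reconnecting C3 to C20 reveals a cyclohexanone (ring A) fused to ring B. Ring B is therefore made by a catalytic enantioselective Diels–Alder addition of (E)-piperylene to a 2-substituted cyclohex-2-enone, which in one operation forms C8–C9 and C5–C10 and sets C8, quaternary C9 and C10. The dienophile is an achiral enone whose two-carbon arm (C11–C12) ends in a primary chloride, inert to Lewis acid and later the handle for the butenolide. Afterwards ring A is cut at C3–C20, C5 is oxidised, and isopropenyl addition closes the lactone.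

Key step: step 5

Atom labels (target): ring B = C5–C10 (C5 bears the lactone oxygen and the isopropenyl group, C8 the methyl, C9 is quaternary); C20 = lactone carbonyl on C9; C1–C3 = ester arm on C10 (C3 = ester carbonyl); C11–C12 = ethylene tether on C9; C13–C16 = butenolide, C13 bonded to C12. Ring A = temporary cyclohexanone C20–C9–C10–C1–C2–C3.

Design remark: the C12 terminus is carried as a chloride, not as an oxygen function. A free C12 hydroxyl would sit gamma to the C20 ester or lactone on a quaternary carbon and could translactonise, and the chloride offers no basic oxygen to the boron catalyst.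

Assumption: the (S)-catalyst is taken to favour the (4aS,8R,8aS) adduct; if the facial sense proved opposite, the (R)-catalyst would be used with nothing else changed.

Step 1
Reactants: 1 cyclohexane-1,3-dione; 2 ethyl bromoacetate
Product: 3 ethyl 2-(2,6-dioxocyclohexyl)acetate
Conditions: KOH (1 equiv), H2O, 0 °C → rt
Reagents that add atoms: none
Why: SN2 C-alkylation of the 1,3-dione enolate with an activated α-halo ester in water, where hydrogen bonding to the enolate oxygens should favour attack through carbon.

Step 2
Reactants: 3 ethyl 2-(2,6-dioxocyclohexyl)acetate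
Product: 4 ethyl 2-(2-ethoxy-6-oxocyclohex-1-en-1-yl)acetate
Conditions: EtOH, TsOH (cat.), toluene, reflux, Dean–Stark
Reagents that add atoms: ethanol, CCO
Why: acid-catalysed enol etherification of a cyclic 1,3-dione with azeotropic removal of water gives the vinylogous ester, the symmetry of 3 allowing only one regioisomer and ethanol matching the ester group.

Step 3
Reactants: 4 ethyl 2-(2-ethoxy-6-oxocyclohex-1-en-1-yl)acetate
Product: 6 2-(2-hydroxyethyl)cyclohex-2-en-1-one, via enol ether diol 5 (not isolated)
Conditions: LiAlH4, THF, 0 °C → rt; then 2 M HCl, 0 °C → rt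
Reagents that add atoms: water, O
Why: Stork–Danheiser carbonyl transposition, in which hydride reduces the ester to the primary alcohol and the vinylogous ester carbonyl by 1,2-addition, and aqueous acid then hydrolyses the enol ether and expels the allylic hydroxyl, leaving the hydroxyethyl arm on the α-carbon of the new enone.

Step 4
Reactants: 6 2-(2-hydroxyethyl)cyclohex-2-en-1-one
Product: 7 2-(2-chloroethyl)cyclohex-2-en-1-one
Conditions: PPh3, N-chlorosuccinimide (premixed), CH2Cl2, 0 °C → rt
Reagents that add atoms: N-chlorosuccinimide, O=C1CCC(=O)N1Cl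
Why: Appel-type deoxychlorination, the primary alcohol being activated as its alkoxyphosphonium salt and displaced by chloride in an SN2 step, with the phosphine consumed by the chlorinating agent before it can meet the enone.

Step 5
Reactants: 7 2-(2-chloroethyl)cyclohex-2-en-1-one; 8 (E)-penta-1,3-diene
Product: 9 (4aS,8R,8aS)-8a-(2-chloroethyl)-8-methyl-3,4,4a,5,8,8a-hexahydronaphthalen-1(2H)-one
Conditions: (S)-3,3-diphenyl-1-(o-tolyl)tetrahydro-1H,3H-pyrrolo[1,2-c][1,3,2]oxazaborole (20 mol%), HNTf2 (18 mol%), 8 (5 equiv), CH2Cl2, −40 → −20 °C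
Reagents that add atoms: none
Why: The protonated oxazaborolidine binds the C20 carbonyl oxygen and makes the enone a stronger two-electron acceptor, so that 8 adds across C9=C10 in a concerted but unsymmetrical [4+2] cycloaddition in which bonding of the CH2 end of the diene (C5) to the β-carbon C10 runs ahead of C8–C9 bonding. The closest known reactions are AlCl3-promoted Diels–Alder additions of 2-alkylcyclohex-2-enones to (E)-piperylene and oxazaborolidinium-catalysed enantioselective additions of acyclic dienes to cyclohex-2-enone. Ring B is closed by intermolecular union of a four-carbon and a two-carbon unit, both new bonds being made suprafacially on each partner. C9 and C10 come out cis because the ring-locked geometry of the dienophile is transferred, the C8 methyl comes out cis to C20 because the E methyl points outward while the carbonyl lies endo beneath the diene, and the absolute sense of all three is set by the catalyst, whose aryl groups should screen one face of the bound enone. The step needs ortho regiochemistry, endo selectivity and enantiofacial selectivity: the first follows from the largest diene HOMO coefficient at C5 meeting the largest LUMO coefficient at C10, the second from secondary overlap under Lewis acid activation, and the third rests on the catalyst alone, since a 2-alkyl enone has no α-C–H to help fix its orientation on boron. The chloroethyl arm offers no basic or acid-labile site to the Lewis acid.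

Step 6
Reactants: 9 (4aS,8R,8aS)-8a-(2-chloroethyl)-8-methyl-3,4,4a,5,8,8a-hexahydronaphthalen-1(2H)-one
Product: 11 (4aS,8R,8aS)-8a-(2-chloroethyl)-2-hydroxy-8-methyl-3,4,4a,5,8,8a-hexahydronaphthalen-1(2H)-one (C2 epimers), via potassium enolate 10 (not isolated)
Conditions: KHMDS, THF, −78 °C; then 2-(phenylsulfonyl)-3-phenyloxaziridine, −78 °C; NH4Cl aq.
Reagents that add atoms: 2-(phenylsulfonyl)-3-phenyloxaziridine, O=S(=O)(c1ccccc1)N1OC1c1ccccc1
Why: Davis enolate hydroxylation, in which the ketone can enolise only toward C3 because C9 is quaternary, the potassium enolate should be oxidised at −78 °C faster than it can displace the remote primary chloride, and the configuration of the new C3 carbinol is irrelevant because that carbon becomes a carbonyl in step 7.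

Step 7
Reactants: 11 (4aS,8R,8aS)-8a-(2-chloroethyl)-2-hydroxy-8-methyl-3,4,4a,5,8,8a-hexahydronaphthalen-1(2H)-one
Product: 12 methyl (1S,2R,6S)-1-(2-chloroethyl)-2-methyl-6-(3-oxopropyl)cyclohex-3-ene-1-carboxylate
Conditions: Pb(OAc)4, MeOH/toluene (1:1), 0 °C → rt
Reagents that add atoms: methanol, CO
Why: Criegee-type oxidative cleavage of an α-ketol, the C20 hemiketal formed in methanol behaving as a 1,2-diol so that the C20–C3 bond breaks to leave C20 as the methyl ester and C3 as the aldehyde without touching C9, C10 or the C6=C7 alkene.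

Step 8
Reactants: 12 methyl (1S,2R,6S)-1-(2-chloroethyl)-2-methyl-6-(3-oxopropyl)cyclohex-3-ene-1-carboxylate
Product: 13 3-[(1S,5R,6S)-6-(2-chloroethyl)-6-(methoxycarbonyl)-5-methylcyclohex-3-en-1-yl]propanoic acid
Conditions: NaClO2, NaH2PO4, 2-methyl-2-butene, t-BuOH/H2O, rt
Reagents that add atoms: sodium chlorite, [Na+].[O-]Cl=O
Why: Pinnick oxidation takes the aldehyde to the acid under buffered conditions, the alkene scavenger intercepting hypochlorous acid so that C6=C7 is spared, and no epimerisable centre lies next to the aldehyde.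

Step 9
Reactants: 13 3-[(1S,5R,6S)-6-(2-chloroethyl)-6-(methoxycarbonyl)-5-methylcyclohex-3-en-1-yl]propanoic acid
Product: 14 methyl (1S,2R,6S)-1-(2-chloroethyl)-6-(3-methoxy-3-oxopropyl)-2-methylcyclohex-3-ene-1-carboxylate
Conditions: TMSCHN2, toluene/MeOH (4:1), 0 °C
Reagents that add atoms: trimethylsilyldiazomethane, C[Si](C)(C)C=[N+]=[N-]
Why: methyl esterification by proton transfer from the acid to the diazo compound and O-methylation of the carboxylate with loss of nitrogen, under neutral conditions that leave chloride, alkene and the hindered ester untouched.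

Step 10
Reactants: 14 methyl (1S,2R,6S)-1-(2-chloroethyl)-6-(3-methoxy-3-oxopropyl)-2-methylcyclohex-3-ene-1-carboxylate
Product: 15 methyl (1R,2R,6R)-1-(2-chloroethyl)-6-(3-methoxy-3-oxopropyl)-2-methyl-5-oxocyclohex-3-ene-1-carboxylate
Conditions: Rh2(caprolactamate)4 (1 mol%), t-BuOOH (70% in H2O, 5 equiv), 1,2-dichloroethane, 40 °C
Reagents that add atoms: tert-butyl hydroperoxide, CC(C)(C)OO
Why: dirhodium-catalysed allylic oxidation, in which the tert-butylperoxyl radical should abstract the exposed C5 methylene hydrogen in preference to the C8 methine flanked by quaternary C9, and capture of the allyl radical at C5, the end remote from the C8/C9 congestion, gives a mixed peroxide that collapses to the C5 enone.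

Step 11
Reactants: 15 methyl (1R,2R,6R)-1-(2-chloroethyl)-6-(3-methoxy-3-oxopropyl)-2-methyl-5-oxocyclohex-3-ene-1-carboxylate
Product: 16 methyl (1R,2R,6R)-1-(2-chloroethyl)-2-(3-methoxy-3-oxopropyl)-6-methyl-3-oxocyclohexane-1-carboxylate
Conditions: H2 (1 atm), 10% Pd/C, EtOAc, rt
Reagents that add atoms: none
Why: heterogeneous catalytic hydrogenation saturates the conjugated C6=C7 bond without creating a stereocentre, and the neutral medium leaves the α-centre C10, both esters and the primary chloride unchanged.

Step 12
Reactants: 16 methyl (1R,2R,6R)-1-(2-chloroethyl)-2-(3-methoxy-3-oxopropyl)-6-methyl-3-oxocyclohexane-1-carboxylate; 17 isopropenylmagnesium bromide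
Product: 19 methyl 3-[(1R,2R,5S,8R)-1-(2-chloroethyl)-2-methyl-7-oxo-5-(prop-1-en-2-yl)-6-oxabicyclo[3.2.1]octan-8-yl]propanoate, via dichlorocerium alkoxide 18 (not isolated)
Conditions: CeCl3 (anhydrous, 2 equiv), 17 (1.8 equiv), THF, −78 °C; add 16; −78 → 0 °C; NH4Cl aq.
Reagents that add atoms: none
Why: organocerium 1,2-addition followed by lactonisation, in which the axial C20 ester of the favoured chair blocks the axial approach to C5, so the nucleophile enters equatorially and the resulting axial alkoxide, cis and 1,3-diaxial to C20, acylates on that ester to close the bridging five-membered lactone and fix C5, while the weakly basic reagent neither enolises the ketone nor attacks the esters at low temperature.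

Step 13
Reactants: 19 methyl 3-[(1R,2R,5S,8R)-1-(2-chloroethyl)-2-methyl-7-oxo-5-(prop-1-en-2-yl)-6-oxabicyclo[3.2.1]octan-8-yl]propanoate
Product: 20 methyl 3-[(1R,2R,5S,8R)-1-(2-iodoethyl)-2-methyl-7-oxo-5-(prop-1-en-2-yl)-6-oxabicyclo[3.2.1]octan-8-yl]propanoate
Conditions: NaI, 2-butanone, 80 °C
Reagents that add atoms: sodium iodide, [Na+].[I-]
Why: Finkelstein exchange, iodide displacing the primary chloride at C12 by SN2 and driven by precipitation of NaCl, while the hindered lactone and the methyl ester are inert to iodide at this temperature.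

Step 14
Reactants: 20 methyl 3-[(1R,2R,5S,8R)-1-(2-iodoethyl)-2-methyl-7-oxo-5-(prop-1-en-2-yl)-6-oxabicyclo[3.2.1]octan-8-yl]propanoate; 21 3-bromofuran-2(5H)-one
Product: 23 methyl 3-[(1R,2R,5S,8R)-2-methyl-7-oxo-1-[2-(2-oxo-2,5-dihydrofuran-3-yl)ethyl]-5-(prop-1-en-2-yl)-6-oxabicyclo[3.2.1]octan-8-yl]propanoate (CNP0209666.1), via alkylzinc iodide 22 (not isolated)
Conditions: Zn dust (activated with 1,2-dibromoethane and TMSCl), DMA, 35 °C; then 21, PdCl2(dppf) (5 mol%), THF/DMA, rt
Reagents that add atoms: none
Why: Negishi coupling, in which zinc inserts into the primary C–I bond to give an alkylzinc iodide that tolerates both esters, and zerovalent palladium then adds oxidatively to the activated vinyl C–Br bond of 21, transmetalates and eliminates reductively to form C12–C13, the bidentate phosphine suppressing β-hydride loss.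

Compound list
1 | cyclohexane-1,3-dione | O=C1CCCC(=O)C1 | starting material
2 | ethyl bromoacetate | CCOC(=O)CBr | starting material
3 | ethyl 2-(2,6-dioxocyclohexyl)acetate | CCOC(=O)CC1C(=O)CCCC1=O | intermediate
4 | ethyl 2-(2-ethoxy-6-oxocyclohex-1-en-1-yl)acetate | CCOC(=O)CC1=C(OCC)CCCC1=O | intermediate
5 | 3-ethoxy-2-(2-hydroxyethyl)cyclohex-2-en-1-ol (racemic, not isolated) | OCCC1=C(OCC)CCCC1O | intermediate
6 | 2-(2-hydroxyethyl)cyclohex-2-en-1-one | O=C1CCCC=C1CCO | intermediate
7 | 2-(2-chloroethyl)cyclohex-2-en-1-one | O=C1CCCC=C1CCCl | intermediate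
8 | (E)-penta-1,3-diene | C=C/C=C/C | starting material
9 | (4aS,8R,8aS)-8a-(2-chloroethyl)-8-methyl-3,4,4a,5,8,8a-hexahydronaphthalen-1(2H)-one (cis-fused; C8 methyl cis to the carbonyl-bearing bond) | C1C=C[C@@H](C)[C@@](CCCl)(C(=O)CCC2)[C@H]12 | intermediate
10 | potassium (4aS,8R,8aS)-8a-(2-chloroethyl)-8-methyl-3,4,4a,5,8,8a-hexahydronaphthalen-1-olate (not isolated) | C1C=C[C@@H](C)[C@@](CCCl)(C([O-])=CCC2)[C@H]12.[K+] | intermediate
11 | (4aS,8R,8aS)-8a-(2-chloroethyl)-2-hydroxy-8-methyl-3,4,4a,5,8,8a-hexahydronaphthalen-1(2H)-one (C2 epimers) | C1C=C[C@@H](C)[C@@](CCCl)(C(=O)C(O)CC2)[C@H]12 | intermediate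
12 | methyl (1S,2R,6S)-1-(2-chloroethyl)-2-methyl-6-(3-oxopropyl)cyclohex-3-ene-1-carboxylate | C1C=C[C@@H](C)[C@@](CCCl)(C(=O)OC)[C@H]1CCC=O | intermediate
13 | 3-[(1S,5R,6S)-6-(2-chloroethyl)-6-(methoxycarbonyl)-5-methylcyclohex-3-en-1-yl]propanoic acid | C1C=C[C@@H](C)[C@@](CCCl)(C(=O)OC)[C@H]1CCC(=O)O | intermediate
14 | methyl (1S,2R,6S)-1-(2-chloroethyl)-6-(3-methoxy-3-oxopropyl)-2-methylcyclohex-3-ene-1-carboxylate | C1C=C[C@@H](C)[C@@](CCCl)(C(=O)OC)[C@H]1CCC(=O)OC | intermediate
15 | methyl (1R,2R,6R)-1-(2-chloroethyl)-6-(3-methoxy-3-oxopropyl)-2-methyl-5-oxocyclohex-3-ene-1-carboxylate | O=C1C=C[C@@H](C)[C@@](CCCl)(C(=O)OC)[C@H]1CCC(=O)OC | intermediate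
16 | methyl (1R,2R,6R)-1-(2-chloroethyl)-2-(3-methoxy-3-oxopropyl)-6-methyl-3-oxocyclohexane-1-carboxylate | O=C1CC[C@@H](C)[C@@](CCCl)(C(=O)OC)[C@H]1CCC(=O)OC | intermediate
17 | isopropenylmagnesium bromide (prop-1-en-2-ylmagnesium bromide) | C=C(C)[Mg]Br | starting material
18 | dichlorocerium alkoxide of methyl (1R,2R,3S,6R)-1-(2-chloroethyl)-3-hydroxy-2-(3-methoxy-3-oxopropyl)-6-methyl-3-(prop-1-en-2-yl)cyclohexane-1-carboxylate (not isolated) | C=C(C)[C@]1([O-])CC[C@@H](C)[C@@](CCCl)(C(=O)OC)[C@H]1CCC(=O)OC.[Ce+3].[Cl-].[Cl-] | intermediate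
19 | methyl 3-[(1R,2R,5S,8R)-1-(2-chloroethyl)-2-methyl-7-oxo-5-(prop-1-en-2-yl)-6-oxabicyclo[3.2.1]octan-8-yl]propanoate | C=C(C)[C@@]12CC[C@@H](C)[C@@](CCCl)(C(=O)O1)[C@H]2CCC(=O)OC | intermediate
20 | methyl 3-[(1R,2R,5S,8R)-1-(2-iodoethyl)-2-methyl-7-oxo-5-(prop-1-en-2-yl)-6-oxabicyclo[3.2.1]octan-8-yl]propanoate | C=C(C)[C@@]12CC[C@@H](C)[C@@](CCI)(C(=O)O1)[C@H]2CCC(=O)OC | intermediate
21 | 3-bromofuran-2(5H)-one | O=C1OCC=C1Br | starting material
22 | [2-[(1R,2R,5S,8R)-8-(3-methoxy-3-oxopropyl)-2-methyl-7-oxo-5-(prop-1-en-2-yl)-6-oxabicyclo[3.2.1]octan-1-yl]ethyl]zinc iodide (not isolated) | C=C(C)[C@@]12CC[C@@H](C)[C@@](CC[Zn]I)(C(=O)O1)[C@H]2CCC(=O)OC | intermediate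
23 | methyl 3-[(1R,2R,5S,8R)-2-methyl-7-oxo-1-[2-(2-oxo-2,5-dihydrofuran-3-yl)ethyl]-5-(prop-1-en-2-yl)-6-oxabicyclo[3.2.1]octan-8-yl]propanoate (CNP0209666.1) | C=C(C)[C@@]12CC[C@@H](C)[C@@](CCC3=CCOC3=O)(C(=O)O1)[C@H]2CCC(=O)OC | target

Total step count: 14. Longest linear sequence: 14 steps (1 to 23); 8, 17 and 21 are purchased and enter at steps 5, 12 and 14.

Steps most likely to fail

Step 5. The risk is weak or reversed enantiofacial discrimination, because a 2-alkyl enone cannot adopt the binding mode that orients unsubstituted cycloalkenones on the catalyst; turnover with an α-substituted dienophile may also be slow. The fallback gives up catalyst control. Setting out from 7 and 8, the cycloaddition would be run with AlCl3 in toluene at room temperature, a combination with direct precedent for 2-alkylcyclohex-2-enones and (E)-piperylene that keeps the ortho and endo preferences. It would give 9 as a racemate together with its mirror image, the (4aR,8S,8aR)-octalone F1. The two would be separated by preparative chromatography on a cellulose tris(3,5-dimethylphenylcarbamate) stationary phase, and the (4aS,8R,8aS) enantiomer rejoins the route as 9.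

Step 10. The risk is regiochemical scrambling: hydrogen abstraction at the C8 methine, or oxygen delivery to C7 of the allyl radical, would give isomeric enones. The fallback replaces the radical process by a pericyclic one. Setting out from 14, catalytic SeO2 with t-BuOOH in CH2Cl2 would act by an ene reaction and [2,3]-sigmatropic shift, which returns the double bond to C6=C7 and should place oxygen on the methylene C5 in preference to the methine C8. This would give the C5 allylic alcohol F2 as a mixture of carbinol epimers. It would be oxidised without delay with Dess–Martin periodinane in CH2Cl2, before it can lactonise, and the route is rejoined at 15.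

Step 12. The risk is misdirected acyl transfer: the C5 alkoxide could close a six-membered lactone on the unhindered C3 ester instead of the five-membered one on C20, or the reagent could add to the C3 ester. The fallback removes the C3 ester as an acyl donor. Setting out from 16, LiOH (1 equiv) in THF/H2O at 0 °C should hydrolyse only the C3 ester, the C20 ester on quaternary C9 being much slower, to give the keto acid F3. With 2.5 equiv of the cerium reagent at −78 °C the carboxylate is inert and the ketone is attacked as before. The resulting tertiary hydroxy acid F4 (formed as its alkoxide, not isolated) can acylate only on C20 and would give the lactone acid F5. Trimethylsilyldiazomethane in toluene/MeOH then returns the route to 19.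

Further compounds
F1 | step 5 | (4aR,8S,8aR)-8a-(2-chloroethyl)-8-methyl-3,4,4a,5,8,8a-hexahydronaphthalen-1(2H)-one (mirror image of 9) | C1C=C[C@H](C)[C@](CCCl)(C(=O)CCC2)[C@@H]12
F2 | step 10 | methyl (1R,2R,5RS,6R)-1-(2-chloroethyl)-5-hydroxy-6-(3-methoxy-3-oxopropyl)-2-methylcyclohex-3-ene-1-carboxylate | OC1C=C[C@@H](C)[C@@](CCCl)(C(=O)OC)[C@H]1CCC(=O)OC
F3 | step 12 | 3-[(1R,2R,3R)-2-(2-chloroethyl)-2-(methoxycarbonyl)-3-methyl-6-oxocyclohexyl]propanoic acid | O=C1CC[C@@H](C)[C@@](CCCl)(C(=O)OC)[C@H]1CCC(=O)O
F4 | step 12 | 3-[(1R,2R,3R,6S)-2-(2-chloroethyl)-6-hydroxy-2-(methoxycarbonyl)-3-methyl-6-(prop-1-en-2-yl)cyclohexyl]propanoic acid | C=C(C)[C@]1(O)CC[C@@H](C)[C@@](CCCl)(C(=O)OC)[C@H]1CCC(=O)O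
F5 | step 12 | 3-[(1R,2R,5S,8R)-1-(2-chloroethyl)-2-methyl-7-oxo-5-(prop-1-en-2-yl)-6-oxabicyclo[3.2.1]octan-8-yl]propanoic acid | C=C(C)[C@@]12CC[C@@H](C)[C@@](CCCl)(C(=O)O1)[C@H]2CCC(=O)O
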